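**Plan**
- Retrosynthesis: the N-ring is opened at N2–C1 and C1–C8a (iminium/arene closure, with acetaldehyde supplying C1 and its methyl). Next the C5–C8' biaryl bond is cut (Suzuki–Miyaura), then C4–C4a (aryllithium plus a D-alaninol-derived cyclic sulfamidate). The naphthalene is cut across an aryne/2-methoxyfuran Diels–Alder.
- Forward: the naphthalene ring is made first and turned into boronate 8 (steps 1–3). The bought benzene ring receives its side chain and a bromine at C5 (steps 4–6). The biaryl is joined (step 7), the Boc carbon is reduced to N-methyl and the phenol is freed (steps 8–9). The tetrahydroisoquinoline N-ring is closed last (step 10).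
- Enabling feature: in 18 the ring carbon C8a is ortho to the free C8 hydroxyl and para to the C6 methoxyl, and C5, the other carbon ortho to the side chain, carries the naphthyl group. An N-methyl iminium ion on the side-chain nitrogen can therefore close only the six-membered N-ring, at C8a, under mild acid.
- Stereochemistry: C3 (R) comes unchanged from sulfamidate 11. C1 (R) is set in step 10, trans to C3, by allylic strain in the N-methyl iminium ion.
- Helpers: the triisopropylsilyl ether protects the phenol and steers the bromination; the Boc carbonyl carbon ends up as the N-methyl group.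

Key step: step 10

Assumption: the structure as given fixes only C1 and C3; rotation about the tri-ortho-substituted C5–C8' bond is expected to be slow, so 16–18 and 21 are expected as pairs of atropo-diastereomers, carried on together and separable as diastereomers at the end.

**Route**

Step 1
Reactants: 1 1-bromo-3-methoxy-5-methylbenzene; 2 2-methoxyfuran
Product: 6 4,5-dimethoxy-7-methylnaphthalen-1-ol, via aryllithium 3 (not isolated), via aryne 4 (not isolated), via cycloadduct 5 (not isolated)
Conditions: LiN(iPr)2 (1.2 equiv), 2 (3 equiv), THF, –78 °C → rt; then 1 M HCl, rt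
Reagents that add atoms: none
Why: Lithiation of 1 between Br and OMe and loss of LiBr give a 3-methoxybenzyne whose more electrophilic carbon (meta to OMe) should be attacked by C5 of the furan, so that the aryne–furan Diels–Alder reaction joins the two methoxy-bearing carbons head to head and the bridgehead ketal of 5 opens on acid work-up to the 4-methoxy-1-naphthol 6.

Step 2
Reactants: 6 4,5-dimethoxy-7-methylnaphthalen-1-ol
Product: 7 4,5-dimethoxy-7-methylnaphthalen-1-yl trifluoromethanesulfonate
Conditions: Tf2O, pyridine, CH2Cl2, 0 °C (6 used directly, under argon)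
Reagents that add atoms: trifluoromethanesulfonic anhydride, O=S(=O)(OS(=O)(=O)C(F)(F)F)C(F)(F)F
Why: O-Sulfonylation of a naphthol is routine and turns the oxidation-prone electron-rich naphthol into a stable cross-coupling electrophile at the carbon that becomes C8'.

Step 3
Reactants: 7 4,5-dimethoxy-7-methylnaphthalen-1-yl trifluoromethanesulfonate
Product: 8 2-(4,5-dimethoxy-7-methylnaphthalen-1-yl)-4,4,5,5-tetramethyl-1,3,2-dioxaborolane
Conditions: PdCl2(dppf) [dppf = 1,1'-bis(diphenylphosphino)ferrocene] (5 mol %), B2pin2, KOAc, 1,4-dioxane, 90 °C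
Reagents that add atoms: bis(pinacolato)diboron, CC1(C)OB(OC1(C)C)B1OC(C)(C)C(C)(C)O1
Why: Miyaura borylation of an aryl triflate places boron on the less hindered naphthyl partner, so that the later coupling does not need a di-ortho-substituted, protodeboronation-prone boronate on the benzene ring.

Step 4
Reactants: 9 3-bromo-5-methoxyphenol
Product: 10 (3-bromo-5-methoxyphenoxy)triisopropylsilane
Conditions: iPr3SiCl, imidazole, DMF, rt
Reagents that add atoms: chlorotriisopropylsilane, CC(C)[Si](Cl)(C(C)C)C(C)C
Why: Silylation of a phenol masks the acidic OH for the lithiation that follows and installs a bulky group that later shields both of its ortho positions.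

Step 5
Reactants: 10 (3-bromo-5-methoxyphenoxy)triisopropylsilane; 11 tert-butyl (4R)-4-methyl-1,2,3-oxathiazolidine-3-carboxylate 2,2-dioxide
Product: 14 tert-butyl N-[(2R)-1-[3-methoxy-5-(triisopropylsilyloxy)phenyl]propan-2-yl]carbamate, via aryllithium 12 (not isolated), via lithium sulfamate 13 (not isolated)
Conditions: n-BuLi, THF, –78 °C; then 11, –78 → 0 °C; then 1 M aq. citric acid, rt
Reagents that add atoms: none
Why: Bromine–lithium exchange and SN2 opening of the cyclic sulfamidate at its primary C–O carbon form C4–C4a without touching the stereocentre, so the R configuration of the D-alaninol-derived reagent is kept as C3, and mild acid hydrolysis of the N-sulfamate leaves the Boc group in place.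

Step 6
Reactants: 14 tert-butyl N-[(2R)-1-[3-methoxy-5-(triisopropylsilyloxy)phenyl]propan-2-yl]carbamate
Product: 15 tert-butyl N-[(2R)-1-[2-bromo-3-methoxy-5-(triisopropylsilyloxy)phenyl]propan-2-yl]carbamate
Conditions: NBS (1.0 equiv), MeCN, 0 °C, dark
Reagents that add atoms: N-bromosuccinimide, O=C1CCC(=O)N1Br
Why: In this electrophilic aromatic bromination the two ring positions ortho to the bulky silyl ether are shielded, so bromine should enter para to the silyloxy group and ortho to the methoxyl, at the carbon that becomes C5.

Step 7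
Reactants: 15 tert-butyl N-[(2R)-1-[2-bromo-3-methoxy-5-(triisopropylsilyloxy)phenyl]propan-2-yl]carbamate; 8 2-(4,5-dimethoxy-7-methylnaphthalen-1-yl)-4,4,5,5-tetramethyl-1,3,2-dioxaborolane
Product: 16 tert-butyl N-[(2R)-1-[2-(4,5-dimethoxy-7-methylnaphthalen-1-yl)-3-methoxy-5-(triisopropylsilyloxy)phenyl]propan-2-yl]carbamate
Conditions: Pd(OAc)2 (5 mol %), SPhos (2-dicyclohexylphosphino-2',6'-dimethoxybiphenyl, 10 mol %), K3PO4, toluene/H2O (10:1), 100 °C
Reagents that add atoms: none
Why: A Suzuki–Miyaura coupling with a bulky electron-rich dialkylbiarylphosphine is the established way to a tri-ortho-substituted biaryl from a di-ortho-substituted bromide and a 1-naphthylboronate, and since no element controls the new C5–C8' axis both rotamers are expected.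

Step 8
Reactants: 16 tert-butyl N-[(2R)-1-[2-(4,5-dimethoxy-7-methylnaphthalen-1-yl)-3-methoxy-5-(triisopropylsilyloxy)phenyl]propan-2-yl]carbamate
Product: 17 (2R)-1-[2-(4,5-dimethoxy-7-methylnaphthalen-1-yl)-3-methoxy-5-(triisopropylsilyloxy)phenyl]-N-methylpropan-2-amine
Conditions: LiAlH4, THF, 65 °C; aq. NaOH work-up
Reagents that add atoms: none
Why: Hydride reduction of a carbamate to the N-methyl amine makes the Boc carbonyl carbon the N-methyl group of the target, while the hindered aryl silyl ether and the aryl methyl ethers should be inert.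

Step 9
Reactants: 17 (2R)-1-[2-(4,5-dimethoxy-7-methylnaphthalen-1-yl)-3-methoxy-5-(triisopropylsilyloxy)phenyl]-N-methylpropan-2-amine
Product: 18 4-(4,5-dimethoxy-7-methylnaphthalen-1-yl)-3-methoxy-5-[(2R)-2-(methylamino)propyl]phenol
Conditions: Bu4NF, THF, 0 °C → rt
Reagents that add atoms: none
Why: Fluoride cleavage of the silyl ether frees the C8 hydroxyl, which is needed small and unprotected to activate C8a and to keep peri strain low in the ring closure.

Step 10
Reactants: 18 4-(4,5-dimethoxy-7-methylnaphthalen-1-yl)-3-methoxy-5-[(2R)-2-(methylamino)propyl]phenol; 19 acetaldehyde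
Product: 21 ancistrocongoline B [(1R,3R)-5-(4,5-dimethoxy-7-methylnaphthalen-1-yl)-6-methoxy-1,2,3-trimethyl-1,2,3,4-tetrahydroisoquinolin-8-ol], via iminium ion 20 (not isolated)
Conditions: MeCHO (1.5 equiv), CF3CO2H (1.2 equiv), CH2Cl2, 4 Å molecular sieves, 0 °C → rt
Reagents that add atoms: none
Why: The secondary amine of 18 condenses with acetaldehyde to the N-methyl iminium ion 20, whose carbon is attacked by C8a (ortho to the free C8–OH, para to C6–OMe) in an intramolecular Mannich-type electrophilic substitution, and loss of the C8a proton restores the arene and gives 21. The closest known reaction type is the Pictet–Spengler cyclisation of N-alkyl 1-arylpropan-2-amines with acetaldehyde, which is known to favour trans-1,3-dimethyl products. The N-ring closes in the 6-endo-trig mode, the C=N+ bond lying inside the new ring. The new stereocentre C1 is controlled by C3: allylic strain with the in-plane N-methyl group puts the C3 methyl pseudoaxial in the half-chair transition state, and the iminium methyl sits anti to the C3 branch and so ends pseudoequatorial, which places the two methyl groups trans and makes C1 R from C3 R. The step needs regioselectivity (secured because C5, the only other carbon ortho to the side chain, bears the naphthyl group and C7 cannot be reached by the tether), diastereoselectivity (secured by the N-methyl group together with the small free hydroxyl at C8) and chemoselectivity against a further hydroxyalkylation at C7 (secured by little excess aldehyde at low temperature). Because the nitrogen already carries its methyl group and the phenol is free, this closure forms N2–C1 and C1–C8a, sets the last stereocentre and ends the synthesis in one operation.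

**Compound list**

1 | 1-bromo-3-methoxy-5-methylbenzene | COc1cc(C)cc(Br)c1 | starting material
2 | 2-methoxyfuran | COc1ccco1 | starting material
3 | (2-bromo-6-methoxy-4-methylphenyl)lithium | COc1cc(C)cc(Br)c1[Li] | intermediate
4 | 3-methoxy-5-methylbenzyne (1,2-didehydro-3-methoxy-5-methylbenzene) | COC1=CC(C)=CC#C1 | intermediate
5 | 4,5-dimethoxy-7-methyl-1,4-dihydro-1,4-epoxynaphthalene (racemic) | COc1cc(C)cc2c1C1(OC)C=CC2O1 | intermediate
6 | 4,5-dimethoxy-7-methylnaphthalen-1-ol | COc1ccc(O)c2cc(C)cc(OC)c12 | intermediate
7 | 4,5-dimethoxy-7-methylnaphthalen-1-yl trifluoromethanesulfonate | COc1ccc(OS(=O)(=O)C(F)(F)F)c2cc(C)cc(OC)c12 | intermediate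
8 | 2-(4,5-dimethoxy-7-methylnaphthalen-1-yl)-4,4,5,5-tetramethyl-1,3,2-dioxaborolane | COc1ccc(B2OC(C)(C)C(C)(C)O2)c2cc(C)cc(OC)c12 | intermediate
9 | 3-bromo-5-methoxyphenol | COc1cc(O)cc(Br)c1 | starting material
10 | (3-bromo-5-methoxyphenoxy)triisopropylsilane | COc1cc(Br)cc(O[Si](C(C)C)(C(C)C)C(C)C)c1 | intermediate
11 | tert-butyl (4R)-4-methyl-1,2,3-oxathiazolidine-3-carboxylate 2,2-dioxide | C[C@@H]1COS(=O)(=O)N1C(=O)OC(C)(C)C | starting material
12 | [3-methoxy-5-(triisopropylsilyloxy)phenyl]lithium | COc1cc([Li])cc(O[Si](C(C)C)(C(C)C)C(C)C)c1 | intermediate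
13 | lithium N-(tert-butoxycarbonyl)-N-[(2R)-1-[3-methoxy-5-(triisopropylsilyloxy)phenyl]propan-2-yl]sulfamate | C[C@H](Cc1cc(OC)cc(O[Si](C(C)C)(C(C)C)C(C)C)c1)N(C(=O)OC(C)(C)C)S(=O)(=O)[O-].[Li+] | intermediate
14 | tert-butyl N-[(2R)-1-[3-methoxy-5-(triisopropylsilyloxy)phenyl]propan-2-yl]carbamate | C[C@H](Cc1cc(OC)cc(O[Si](C(C)C)(C(C)C)C(C)C)c1)NC(=O)OC(C)(C)C | intermediate
15 | tert-butyl N-[(2R)-1-[2-bromo-3-methoxy-5-(triisopropylsilyloxy)phenyl]propan-2-yl]carbamate | C[C@H](Cc1cc(O[Si](C(C)C)(C(C)C)C(C)C)cc(OC)c1Br)NC(=O)OC(C)(C)C | intermediate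
16 | tert-butyl N-[(2R)-1-[2-(4,5-dimethoxy-7-methylnaphthalen-1-yl)-3-methoxy-5-(triisopropylsilyloxy)phenyl]propan-2-yl]carbamate (both rotamers about the biaryl axis) | C[C@H](Cc1cc(O[Si](C(C)C)(C(C)C)C(C)C)cc(OC)c1-c1ccc(OC)c2c(OC)cc(C)cc12)NC(=O)OC(C)(C)C | intermediate
17 | (2R)-1-[2-(4,5-dimethoxy-7-methylnaphthalen-1-yl)-3-methoxy-5-(triisopropylsilyloxy)phenyl]-N-methylpropan-2-amine | CN[C@H](C)Cc1cc(O[Si](C(C)C)(C(C)C)C(C)C)cc(OC)c1-c1ccc(OC)c2c(OC)cc(C)cc12 | intermediate
18 | 4-(4,5-dimethoxy-7-methylnaphthalen-1-yl)-3-methoxy-5-[(2R)-2-(methylamino)propyl]phenol | CN[C@H](C)Cc1cc(O)cc(OC)c1-c1ccc(OC)c2c(OC)cc(C)cc12 | intermediate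
19 | acetaldehyde | CC=O | starting material
20 | N-[(2R)-1-[2-(4,5-dimethoxy-7-methylnaphthalen-1-yl)-5-hydroxy-3-methoxyphenyl]propan-2-yl]-N-methylethaniminium trifluoroacetate | CC=[N+](C)[C@H](C)Cc1cc(O)cc(OC)c1-c1ccc(OC)c2c(OC)cc(C)cc12.[O-]C(=O)C(F)(F)F | intermediate
21 | ancistrocongoline B, (1R,3R)-5-(4,5-dimethoxy-7-methylnaphthalen-1-yl)-6-methoxy-1,2,3-trimethyl-1,2,3,4-tetrahydroisoquinolin-8-ol | COc1cc(O)c2c(c1-c1ccc(OC)c3c(OC)cc(C)cc13)C[C@@H](C)N(C)[C@@H]2C | target

**Count and risks**

Total step count: 10. Longest linear sequence: 7 steps (steps 4–10 from 9; the naphthalene branch, steps 1–3 then 7–10, is equally long).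

Steps most likely to fail:

1. Step 10. What may go wrong: insufficient facial discrimination when C8a attacks the iminium ion, so that cis and trans products form together, and further hydroxyalkylation of the very electron-rich phenol ring at C7 by the aldehyde. Fallback (C1 set by nucleophilic addition to a preformed ring iminium instead of during ring closure): the fallback sets out from 17. Formylation of the amine (HCO2Et, reflux) would give N-[(2R)-1-[2-(4,5-dimethoxy-7-methylnaphthalen-1-yl)-3-methoxy-5-(triisopropylsilyloxy)phenyl]propan-2-yl]-N-methylformamide F1. A Bischler–Napieralski-type cyclodehydration (Tf2O, 2-chloropyridine, CH2Cl2, –78 → 23 °C) at C8a should then give the 2,3-dimethyl-3,4-dihydroisoquinolinium triflate F2. MeMgBr (THF, –78 °C) should add to C1 anti to the pseudoaxial C3 methyl and give the trans-1,2,3-trimethyl tetrahydroisoquinoline silyl ether F3. Bu4NF in THF then frees the phenol, and the route is rejoined at 21.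

2. Step 1. What may go wrong: cycloaddition in the opposite orientation (methoxy groups apart), addition of diisopropylamine to the aryne, or decomposition of the acid-sensitive methoxyfuran and the oxidation-prone naphthol. Fallback (the C4 oxygen is introduced by para-oxidation of a naphthol, so cycloaddition regiochemistry no longer matters): the fallback sets out from 1. The aryne is generated as before but trapped with furan, to give 5-methoxy-7-methyl-1,4-dihydro-1,4-epoxynaphthalene F4. Acid (cat. HCl, MeOH) should ionise the C–O bond next to the methoxy-bearing ring carbon, where the benzylic cation is stabilised by the ortho methoxyl and para methyl, and so give 5-methoxy-7-methylnaphthalen-1-ol F5. PhI(OAc)2 (2 equiv) in MeOH should oxidise the para position to the quinone monoketal 4,4,5-trimethoxy-7-methylnaphthalen-1(4H)-one F6. Zn in AcOH should aromatise it reductively with loss of methanol, and the route is rejoined at 6.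

3. Step 6. What may go wrong: bromination at the ring carbon para to the methoxyl, or partial loss of the silyl ether followed by over-bromination. Fallback (directed ortho-metalation instead of electrophilic substitution): the fallback sets out from 14. n-BuLi (2.2 equiv, THF, –20 → 0 °C) should deprotonate the carbamate N–H and then the ring carbon flanked by the methoxyl and the side chain, both of which direct there while the silyl ether shields the other positions, to give the N,2-dilithio derivative of 14 F7. Quenching with BrCCl2CCl2Br introduces the bromine, and the route is rejoined at 15.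

**Further compounds**

F1 | step 10 | N-[(2R)-1-[2-(4,5-dimethoxy-7-methylnaphthalen-1-yl)-3-methoxy-5-(triisopropylsilyloxy)phenyl]propan-2-yl]-N-methylformamide | O=CN(C)[C@H](C)Cc1cc(O[Si](C(C)C)(C(C)C)C(C)C)cc(OC)c1-c1ccc(OC)c2c(OC)cc(C)cc12
F2 | step 10 | (3R)-5-(4,5-dimethoxy-7-methylnaphthalen-1-yl)-6-methoxy-2,3-dimethyl-8-(triisopropylsilyloxy)-3,4-dihydroisoquinolin-2-ium trifluoromethanesulfonate | C[C@@H]1Cc2c(-c3ccc(OC)c4c(OC)cc(C)cc34)c(OC)cc(O[Si](C(C)C)(C(C)C)C(C)C)c2C=[N+]1C.[O-]S(=O)(=O)C(F)(F)F
F3 | step 10 | (1R,3R)-5-(4,5-dimethoxy-7-methylnaphthalen-1-yl)-6-methoxy-1,2,3-trimethyl-8-(triisopropylsilyloxy)-1,2,3,4-tetrahydroisoquinoline | COc1cc(O[Si](C(C)C)(C(C)C)C(C)C)c2c(c1-c1ccc(OC)c3c(OC)cc(C)cc13)C[C@@H](C)N(C)[C@@H]2C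
F4 | step 1 | 5-methoxy-7-methyl-1,4-dihydro-1,4-epoxynaphthalene (racemic) | COc1cc(C)cc2c1C1C=CC2O1
F5 | step 1 | 5-methoxy-7-methylnaphthalen-1-ol | COc1cc(C)cc2c(O)cccc12
F6 | step 1 | 4,4,5-trimethoxy-7-methylnaphthalen-1(4H)-one | COc1cc(C)cc2c1C(OC)(OC)C=CC2=O
F7 | step 6 | N,2-dilithio derivative of 14, lithium tert-butyl N-[(2R)-1-[2-lithio-3-methoxy-5-(triisopropylsilyloxy)phenyl]propan-2-yl]carbamate | C[C@H](Cc1cc(O[Si](C(C)C)(C(C)C)C(C)C)cc(OC)c1[Li])N([Li])C(=O)OC(C)(C)C
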